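**Retrosynthetic overview**

1. Target ⇒ two deprotections, 6β- and 3α-acylation, C6 oxygen from hydroboration–oxidation–reduction of C5=C6, chain extension at C11 ⇒ diol from reductive opening of a bridged lactone-diene.
2. Key disconnection: C9–C10 and C7–C8 of ring B by a temporary-tether intramolecular Diels–Alder reaction of the 3α-but-2-ynoate of a ring A 1-vinylcyclohexene; ring B and a temporary seven-membered O3–C11 lactone close together.
3. Feature used: the C3 oxygen is axial on the α face of ring A, 1,4 across that ring from C10 and anti to the C20 methyl, and C17–C8=C9–C11 is a but-2-ynoate unit, so an ester on O3 carries C9 to the α face of C10.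
4. Ring A diene ⇐ enol triflate and Stille vinylation ⇐ C10 methylation ⇐ (2S,3R)-hydroxy ketone ⇐ hydroxyl-directed asymmetric hydrogenation of prochiral 2-(hydroxymethyl)-2-methylcyclohexane-1,3-dione (sets C3 and C4 with O3 anti to C19).
5. Ring order: ring A is bought; ring B (with the temporary lactone ring) is formed in the key step; the side chain follows.

Key step: step 9

Remark: labdane numbering is used for all intermediates (C18 = 4α-methyl, C19 = 4β-CH2O carbon, C20 = C10 methyl, C17 = C8 methyl, C11–C16 = side chain). The sense of induction of the (R)-BINAP catalyst in step 2 is assigned by analogy with simple β-hydroxy ketones. The reduction is placed before silylation because a non-directed reduction of the silylated dione would be expected to put the hydroxyl cis to C19.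

Step 1
Reactants: 1 2-methylcyclohexane-1,3-dione
Product: 2 2-(hydroxymethyl)-2-methylcyclohexane-1,3-dione
Conditions: aq. HCHO (37%), cat. Et3N, THF/H2O, rt
Reagents that add atoms: formaldehyde, C=O
Why: Aldol hydroxymethylation of the enolised 1,3-dione at its only nucleophilic carbon (future C4) builds the quaternary carbon carrying C18 and C19, and no stereocenter arises because the product is still mirror-symmetric.

Step 2
Reactants: 2 2-(hydroxymethyl)-2-methylcyclohexane-1,3-dione
Product: 3 (2S,3R)-3-hydroxy-2-(hydroxymethyl)-2-methylcyclohexan-1-one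
Conditions: H2 (50 atm), RuCl2[(R)-BINAP] (1 mol%), MeOH, 30 °C, stopped after one equivalent of H2
Reagents that add atoms: none
Why: Noyori asymmetric hydrogenation of a β-hydroxy ketone, in which the primary hydroxyl and one carbonyl chelate ruthenium so that hydride reaches C3 from the face bearing C19 (3-OH anti to C19), while the ligand chooses between the two enantiotopic carbonyls and so sets C3 and C4 together.

Step 3
Reactants: 3 (2S,3R)-3-hydroxy-2-(hydroxymethyl)-2-methylcyclohexan-1-one
Product: 5 (2S,3R)-2-[(tert-butyldiphenylsilyloxy)methyl]-2-methyl-3-(triethylsilyloxy)cyclohexan-1-one, via primary silyl ether 4 (not isolated)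
Conditions: TBDPSCl, imidazole, DMF, 0 °C; then TESCl, rt
Reagents that add atoms: tert-butyl(chloro)diphenylsilane, CC(C)(C)[Si](Cl)(c1ccccc1)c1ccccc1; chlorotriethylsilane, CC[Si](Cl)(CC)CC
Why: Two silyl ether formations in one flask, the bulky chlorosilane taking the unhindered primary hydroxyl first and the smaller one the secondary hydroxyl, which also blocks retro-aldol cleavage of the β-hydroxy ketone.

Step 4
Reactants: 5 (2S,3R)-2-[(tert-butyldiphenylsilyloxy)methyl]-2-methyl-3-(triethylsilyloxy)cyclohexan-1-one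
Product: 7 (2S,3R)-2-[(tert-butyldiphenylsilyloxy)methyl]-2,6-dimethyl-3-(triethylsilyloxy)cyclohexan-1-one (C6 epimers), via lithium enolate 6 (not isolated)
Conditions: LiN(i-Pr)2, THF, −78 °C; then MeI, DMPU, −78 to −30 °C
Reagents that add atoms: iodomethane, CI
Why: Enolate alkylation in which the C5 ketone can enolise only towards C10 because C4 is quaternary, so the future C20 methyl goes on C10; the new center is irrelevant because C10 becomes trigonal in step 5.

Step 5
Reactants: 7 (2S,3R)-2-[(tert-butyldiphenylsilyloxy)methyl]-2,6-dimethyl-3-(triethylsilyloxy)cyclohexan-1-one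
Product: 9 (5R,6S)-6-[(tert-butyldiphenylsilyloxy)methyl]-2,6-dimethyl-5-(triethylsilyloxy)cyclohex-1-en-1-yl trifluoromethanesulfonate, via potassium enolate 8 (not isolated)
Conditions: KN(SiMe3)2, THF, −78 to 0 °C; then PhNTf2, −78 °C to rt
Reagents that add atoms: N-phenylbis(trifluoromethanesulfonimide), O=S(=O)(N(c1ccccc1)S(=O)(=O)C(F)(F)F)C(F)(F)F
Why: Only one enolate is possible, so O-sulfonylation gives the tetrasubstituted C5=C10 enol triflate regiospecifically, as with 2,2,6-trimethylcyclohexanone.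

Step 6
Reactants: 9 (5R,6S)-6-[(tert-butyldiphenylsilyloxy)methyl]-2,6-dimethyl-5-(triethylsilyloxy)cyclohex-1-en-1-yl trifluoromethanesulfonate; 10 tributyl(vinyl)stannane
Product: 11 tert-butyl{[(1S,6R)-2-ethenyl-1,3-dimethyl-6-(triethylsilyloxy)cyclohex-2-en-1-yl]methoxy}diphenylsilane
Conditions: Pd2(dba)3, AsPh3, LiCl, N-methylpyrrolidinone, 60 °C
Reagents that add atoms: none
Why: Stille coupling of the hindered enol triflate, helped by LiCl and the weakly bound AsPh3 ligand, installs C6=C7 and completes the ring A diene (precedent: 2,6,6-trimethylcyclohexenyl triflate).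

Step 7
Reactants: 11 tert-butyl{[(1S,6R)-2-ethenyl-1,3-dimethyl-6-(triethylsilyloxy)cyclohex-2-en-1-yl]methoxy}diphenylsilane
Product: 12 (1R,2S)-2-[(tert-butyldiphenylsilyloxy)methyl]-3-ethenyl-2,4-dimethylcyclohex-3-en-1-ol
Conditions: PPTS, MeOH/CH2Cl2, 0 °C
Reagents that add atoms: none
Why: Mild acid methanolysis cleaves the triethylsilyl ether much faster than the tert-butyldiphenylsilyl ether, freeing only the 3α-hydroxyl.

Step 8
Reactants: 12 (1R,2S)-2-[(tert-butyldiphenylsilyloxy)methyl]-3-ethenyl-2,4-dimethylcyclohex-3-en-1-ol; 13 but-2-ynoic acid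
Product: 14 (1R,2S)-2-[(tert-butyldiphenylsilyloxy)methyl]-3-ethenyl-2,4-dimethylcyclohex-3-en-1-yl but-2-ynoate
Conditions: DCC, DMAP (cat.), CH2Cl2, −20 to 0 °C
Reagents that add atoms: none
Why: Steglich esterification at low temperature with only catalytic DMAP attaches the tether to O3 while limiting isomerisation of the ynoate to the allenoate.

Step 9
Reactants: 14 (1R,2S)-2-[(tert-butyldiphenylsilyloxy)methyl]-3-ethenyl-2,4-dimethylcyclohex-3-en-1-yl but-2-ynoate
Product: 15 19-(tert-butyldiphenylsilyloxy)-12,13,14,15,16-pentanorlabda-5,8-dien-11,3α-olide (lactone bridging O3 and C11)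
Conditions: 1,2-dichlorobenzene (0.005 M), BHT, base-washed sealed tube, 180 °C
Reagents that add atoms: none
Why: Proposed new method: on heating, the but-2-ynoate held on the axial 3α-oxygen swings under ring A and adds to the s-cis C10=C5–C6=C7 diene in a concerted, asynchronous [4+2] cycloaddition (C7–C8 bonding ahead of C9–C10); the closest known reactions are ester-tethered intramolecular Diels–Alder reactions of alkynoates and the intermolecular Diels–Alder reaction of 2,6,6-trimethyl-1-vinylcyclohexene with acetylenic esters, which already creates this angular methyl and 5,8-diene. Ring B closes as a six-membered 1,4-cyclohexadiene by the cycloaddition itself, and the seven-membered lactone O3–C11–C9–C10–C1–C2–C3 closes in a bridged mode (bicyclo[3.2.2] across a boat ring A) because the tether joins C3 to the diene terminus C10 that lies 1,4 to it. The one new stereocenter, C10, is fixed by the tether: C9 can reach only the α face, syn to O3 and anti to C19 on C4, so the C20 methyl is pushed to the β face. Regiochemistry (C9 to C10, C8 to C7) is imposed by the tether length and agrees with the polarity of the diene, whose unhindered C7 terminus is its most nucleophilic end and attacks the β-carbon of the ynoate. The reactive half-chair with O3 axial should be favoured because the bulky C19 silyloxymethyl group on the allylic C4 prefers the pseudoaxial position trans to it; the open risk is the strain of the bridged transition state (ester forced s-cis, ring A towards a boat) set against a [1,5]-hydrogen shift of the Z-methyl diene at this temperature.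

Step 10
Reactants: 15 19-(tert-butyldiphenylsilyloxy)-12,13,14,15,16-pentanorlabda-5,8-dien-11,3α-olide
Product: 16 19-(tert-butyldiphenylsilyloxy)-12,13,14,15,16-pentanorlabda-5,8-diene-3α,11-diol
Conditions: i-Bu2AlH, CH2Cl2, −78 to 0 °C; aq. potassium sodium tartrate
Reagents that add atoms: none
Why: 1,2-Reduction of the conjugated lactone through the lactol gives the primary allylic alcohol at C11 and releases the 3α-hydroxyl, after which ring A should relax from the boat to the chair with C19 and C20 axial.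

Step 11
Reactants: 16 19-(tert-butyldiphenylsilyloxy)-12,13,14,15,16-pentanorlabda-5,8-diene-3α,11-diol
Product: 17 11-bromo-19-(tert-butyldiphenylsilyloxy)-12,13,14,15,16-pentanorlabda-5,8-dien-3α-ol
Conditions: NBS, Me2S, CH2Cl2, −20 to 0 °C
Reagents that add atoms: N-bromosuccinimide, O=C1CCC(=O)N1Br
Why: Corey–Kim bromination, in which only the allylic alkoxysulfonium salt is displaced by bromide, so the C11 hydroxyl is replaced while the hindered saturated 3α-hydroxyl returns unchanged on work-up.

Step 12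
Reactants: 17 11-bromo-19-(tert-butyldiphenylsilyloxy)-12,13,14,15,16-pentanorlabda-5,8-dien-3α-ol; 18 tert-butyl 3-oxobutanoate
Product: 19 tert-butyl 19-(tert-butyldiphenylsilyloxy)-3α-hydroxy-13-oxo-16-norlabda-5,8-dien-15-oate
Conditions: NaH then n-BuLi on 18 (3 equiv), THF, 0 °C; then 17, 0 °C
Reagents that add atoms: none
Why: Weiler alkylation, in which the terminal carbon of the acetoacetate dianion displaces the primary allylic bromide in an SN2 reaction to form C11–C12, one extra equivalent of dianion taking up the hydroxyl proton.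

Step 13
Reactants: 19 tert-butyl 19-(tert-butyldiphenylsilyloxy)-3α-hydroxy-13-oxo-16-norlabda-5,8-dien-15-oate
Product: 21 tert-butyl (13Z)-19-(tert-butyldiphenylsilyloxy)-13-(diethoxyphosphoryloxy)-3α-hydroxy-16-norlabda-5,8,13-trien-15-oate, via sodium enolate 20 (not isolated)
Conditions: NaH (1.05 equiv), Et2O, 0 °C; then ClP(O)(OEt)2, 0 °C
Reagents that add atoms: diethyl chlorophosphate, CCOP(=O)(Cl)OCC
Why: The chelated sodium enolate of the β-keto ester is O-phosphorylated with retention of its Z geometry (Weiler enol phosphate formation), which fixes the later alkene geometry.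

Step 14
Reactants: 21 tert-butyl (13Z)-19-(tert-butyldiphenylsilyloxy)-13-(diethoxyphosphoryloxy)-3α-hydroxy-16-norlabda-5,8,13-trien-15-oate
Product: 22 tert-butyl (13E)-19-(tert-butyldiphenylsilyloxy)-3α-hydroxylabda-5,8,13-trien-15-oate
Conditions: Me2CuLi (from MeLi and CuI, 4 equiv), Et2O, −78 to −45 °C
Reagents that add atoms: lithium dimethylcuprate, [Li+].C[Cu-]C (from methyllithium, [Li]C, and CuI)
Why: Addition–elimination of the cuprate on the β-phosphoryloxy enoate replaces phosphate by methyl with retention, giving the E enoate with the C16 methyl cis to the ester, the excess reagent covering the free hydroxyl.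

Step 15
Reactants: 22 tert-butyl (13E)-19-(tert-butyldiphenylsilyloxy)-3α-hydroxylabda-5,8,13-trien-15-oate
Product: 23 tert-butyl (13E)-19-(tert-butyldiphenylsilyloxy)-3α-(3-methylbutanoyloxy)labda-5,8,13-trien-15-oate
Conditions: (i-BuCO)2O, DMAP, Et3N, CH2Cl2, rt
Reagents that add atoms: 3-methylbutanoic anhydride, CC(C)CC(=O)OC(=O)CC(C)C
Why: DMAP-catalysed acylation of the axial 3α-hydroxyl, done at this point so that this alcohol cannot be oxidised in step 17.

Step 16
Reactants: 23 tert-butyl (13E)-19-(tert-butyldiphenylsilyloxy)-3α-(3-methylbutanoyloxy)labda-5,8,13-trien-15-oate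
Product: 25 tert-butyl (13E)-19-(tert-butyldiphenylsilyloxy)-6α-hydroxy-3α-(3-methylbutanoyloxy)labda-8,13-dien-15-oate, via 6α-alkylborane 24 (not isolated)
Conditions: BH3·THF (limited excess), THF, 0 °C to rt; then NaBO3·4H2O, H2O, rt
Reagents that add atoms: borane–tetrahydrofuran, B.C1CCOC1 (boron of 24); sodium perborate, [Na+].[Na+].O[B-]1(O)OO[B-](O)(O)OO1 (oxygen at C6 of 25)
Why: Hydroboration–oxidation, in which electrophilic borane should prefer the electron-rich trisubstituted C5=C6 over the electron-poor enoate and the shielded tetrasubstituted C8=C9, with boron on C6 and hydrogen on C5 added syn from the α face because the β face is closed by the axial C19 and C20 groups, which sets 5α-H (trans ring fusion).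

Step 17
Reactants: 25 tert-butyl (13E)-19-(tert-butyldiphenylsilyloxy)-6α-hydroxy-3α-(3-methylbutanoyloxy)labda-8,13-dien-15-oate
Product: 26 tert-butyl (13E)-19-(tert-butyldiphenylsilyloxy)-3α-(3-methylbutanoyloxy)-6-oxolabda-8,13-dien-15-oate
Conditions: Dess–Martin periodinane, NaHCO3, CH2Cl2, 0 °C to rt
Reagents that add atoms: none
Why: Dess–Martin oxidation of the only free hydroxyl gives the 6-ketone under buffered, non-enolising conditions that should leave the β,γ C8=C9 double bond in place.

Step 18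
Reactants: 26 tert-butyl (13E)-19-(tert-butyldiphenylsilyloxy)-3α-(3-methylbutanoyloxy)-6-oxolabda-8,13-dien-15-oate
Product: 27 tert-butyl (13E)-19-(tert-butyldiphenylsilyloxy)-6β-hydroxy-3α-(3-methylbutanoyloxy)labda-8,13-dien-15-oate
Conditions: NaBH4, CeCl3·7H2O, MeOH/THF, −40 °C
Reagents that add atoms: none
Why: Hydride reduction from the open α side, the β approach being blocked by the syn-axial C19 and C20 groups, gives the axial 6β-alcohol as with 6-oxo steroids, and the low temperature avoids conjugation of the C8=C9 double bond.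

Step 19
Reactants: 27 tert-butyl (13E)-19-(tert-butyldiphenylsilyloxy)-6β-hydroxy-3α-(3-methylbutanoyloxy)labda-8,13-dien-15-oate
Product: 28 tert-butyl (13E)-19-(tert-butyldiphenylsilyloxy)-3α,6β-bis(3-methylbutanoyloxy)labda-8,13-dien-15-oate
Conditions: (i-BuCO)2O, DMAP (2 equiv), Et3N, toluene, 80 °C
Reagents that add atoms: 3-methylbutanoic anhydride, CC(C)CC(=O)OC(=O)CC(C)C
Why: Forced DMAP acylation of the 6β-hydroxyl, which is 1,3-diaxial to C19 and C20 and therefore needs heat and a full equivalent of the acyl-transfer catalyst.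

Step 20
Reactants: 28 tert-butyl (13E)-19-(tert-butyldiphenylsilyloxy)-3α,6β-bis(3-methylbutanoyloxy)labda-8,13-dien-15-oate
Product: 30 (13E)-19-(tert-butyldiphenylsilyloxy)-3α,6β-bis(3-methylbutanoyloxy)labda-8,13-dien-15-oic acid, via trimethylsilyl ester 29 (not isolated)
Conditions: Me3SiOTf, 2,6-lutidine, CH2Cl2, 0 °C; then H2O
Reagents that add atoms: trimethylsilyl trifluoromethanesulfonate, C[Si](C)(C)OS(=O)(=O)C(F)(F)F (silyl group of 29 only)
Why: Silyl triflate activates the tert-butyl ester, isobutene is lost and the silyl ester is hydrolysed on work-up, the buffered non-protic conditions sparing the C8=C9 alkene, both isovalerates and the silyl ether.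

Step 21
Reactants: 30 (13E)-19-(tert-butyldiphenylsilyloxy)-3α,6β-bis(3-methylbutanoyloxy)labda-8,13-dien-15-oic acid
Product: 31 (13E)-19-hydroxy-3α,6β-bis(3-methylbutanoyloxy)labda-8,13-dien-15-oic acid (CNP0272110.1)
Conditions: HF·pyridine, pyridine, THF, 0 °C to rt
Reagents that add atoms: none
Why: Buffered fluoride cleaves the primary silyl ether under weakly acidic conditions, so no alkoxide is formed that could take over the neighbouring 6β-acyl group.

**Compound list**

1 | 2-methylcyclohexane-1,3-dione | CC1C(=O)CCCC1=O | starting material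
2 | 2-(hydroxymethyl)-2-methylcyclohexane-1,3-dione | CC1(CO)C(=O)CCCC1=O | intermediate
3 | (2S,3R)-3-hydroxy-2-(hydroxymethyl)-2-methylcyclohexan-1-one | O=C1CCC[C@@H](O)[C@]1(C)CO | intermediate
4 | (2S,3R)-2-[(tert-butyldiphenylsilyloxy)methyl]-3-hydroxy-2-methylcyclohexan-1-one (not isolated) | O=C1CCC[C@@H](O)[C@]1(C)CO[Si](c1ccccc1)(c1ccccc1)C(C)(C)C | intermediate
5 | (2S,3R)-2-[(tert-butyldiphenylsilyloxy)methyl]-2-methyl-3-(triethylsilyloxy)cyclohexan-1-one | O=C1CCC[C@@H](O[Si](CC)(CC)CC)[C@]1(C)CO[Si](c1ccccc1)(c1ccccc1)C(C)(C)C | intermediate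
6 | lithium enolate of 5 (not isolated) | [Li+].[O-]C1=CCC[C@@H](O[Si](CC)(CC)CC)[C@]1(C)CO[Si](c1ccccc1)(c1ccccc1)C(C)(C)C | intermediate
7 | (2S,3R)-2-[(tert-butyldiphenylsilyloxy)methyl]-2,6-dimethyl-3-(triethylsilyloxy)cyclohexan-1-one, C6 epimers | O=C1C(C)CC[C@@H](O[Si](CC)(CC)CC)[C@]1(C)CO[Si](c1ccccc1)(c1ccccc1)C(C)(C)C | intermediate
8 | potassium enolate of 7 (not isolated) | [K+].[O-]C1=C(C)CC[C@@H](O[Si](CC)(CC)CC)[C@]1(C)CO[Si](c1ccccc1)(c1ccccc1)C(C)(C)C | intermediate
9 | (5R,6S)-6-[(tert-butyldiphenylsilyloxy)methyl]-2,6-dimethyl-5-(triethylsilyloxy)cyclohex-1-en-1-yl trifluoromethanesulfonate | O=S(=O)(OC1=C(C)CC[C@@H](O[Si](CC)(CC)CC)[C@]1(C)CO[Si](c1ccccc1)(c1ccccc1)C(C)(C)C)C(F)(F)F | intermediate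
10 | tributyl(vinyl)stannane | C=C[Sn](CCCC)(CCCC)CCCC | starting material
11 | tert-butyl{[(1S,6R)-2-ethenyl-1,3-dimethyl-6-(triethylsilyloxy)cyclohex-2-en-1-yl]methoxy}diphenylsilane | C=CC1=C(C)CC[C@@H](O[Si](CC)(CC)CC)[C@]1(C)CO[Si](c1ccccc1)(c1ccccc1)C(C)(C)C | intermediate
12 | (1R,2S)-2-[(tert-butyldiphenylsilyloxy)methyl]-3-ethenyl-2,4-dimethylcyclohex-3-en-1-ol | C=CC1=C(C)CC[C@@H](O)[C@]1(C)CO[Si](c1ccccc1)(c1ccccc1)C(C)(C)C | intermediate
13 | but-2-ynoic acid | CC#CC(=O)O | starting material
14 | (1R,2S)-2-[(tert-butyldiphenylsilyloxy)methyl]-3-ethenyl-2,4-dimethylcyclohex-3-en-1-yl but-2-ynoate (key-step precursor) | C=CC1=C(C)CC[C@@H](OC(=O)C#CC)[C@]1(C)CO[Si](c1ccccc1)(c1ccccc1)C(C)(C)C | intermediate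
15 | 19-(tert-butyldiphenylsilyloxy)-12,13,14,15,16-pentanorlabda-5,8-dien-11,3α-olide (key-step product) | CC1=C(C(=O)O3)[C@@]2(C)CC[C@@H]3[C@](C)(CO[Si](c4ccccc4)(c4ccccc4)C(C)(C)C)C2=CC1 | intermediate
16 | 19-(tert-butyldiphenylsilyloxy)-12,13,14,15,16-pentanorlabda-5,8-diene-3α,11-diol | CC1=C(CO)[C@@]2(C)CC[C@@H](O)[C@](C)(CO[Si](c3ccccc3)(c3ccccc3)C(C)(C)C)C2=CC1 | intermediate
17 | 11-bromo-19-(tert-butyldiphenylsilyloxy)-12,13,14,15,16-pentanorlabda-5,8-dien-3α-ol | CC1=C(CBr)[C@@]2(C)CC[C@@H](O)[C@](C)(CO[Si](c3ccccc3)(c3ccccc3)C(C)(C)C)C2=CC1 | intermediate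
18 | tert-butyl 3-oxobutanoate | CC(=O)CC(=O)OC(C)(C)C | starting material
19 | tert-butyl 19-(tert-butyldiphenylsilyloxy)-3α-hydroxy-13-oxo-16-norlabda-5,8-dien-15-oate | CC1=C(CCC(=O)CC(=O)OC(C)(C)C)[C@@]2(C)CC[C@@H](O)[C@](C)(CO[Si](c3ccccc3)(c3ccccc3)C(C)(C)C)C2=CC1 | intermediate
20 | sodium (Z)-enolate of 19 (not isolated) | [Na+].CC1=C(CC/C([O-])=C/C(=O)OC(C)(C)C)[C@@]2(C)CC[C@@H](O)[C@](C)(CO[Si](c3ccccc3)(c3ccccc3)C(C)(C)C)C2=CC1 | intermediate
21 | tert-butyl (13Z)-19-(tert-butyldiphenylsilyloxy)-13-(diethoxyphosphoryloxy)-3α-hydroxy-16-norlabda-5,8,13-trien-15-oate | CC1=C(CC/C(OP(=O)(OCC)OCC)=C/C(=O)OC(C)(C)C)[C@@]2(C)CC[C@@H](O)[C@](C)(CO[Si](c3ccccc3)(c3ccccc3)C(C)(C)C)C2=CC1 | intermediate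
22 | tert-butyl (13E)-19-(tert-butyldiphenylsilyloxy)-3α-hydroxylabda-5,8,13-trien-15-oate | CC1=C(CC/C(C)=C/C(=O)OC(C)(C)C)[C@@]2(C)CC[C@@H](O)[C@](C)(CO[Si](c3ccccc3)(c3ccccc3)C(C)(C)C)C2=CC1 | intermediate
23 | tert-butyl (13E)-19-(tert-butyldiphenylsilyloxy)-3α-(3-methylbutanoyloxy)labda-5,8,13-trien-15-oate | CC1=C(CC/C(C)=C/C(=O)OC(C)(C)C)[C@@]2(C)CC[C@@H](OC(=O)CC(C)C)[C@](C)(CO[Si](c3ccccc3)(c3ccccc3)C(C)(C)C)C2=CC1 | intermediate
24 | 6α-boryl-5α-H adduct of 23, drawn as the monoalkylborane (not isolated) | CC1=C(CC/C(C)=C/C(=O)OC(C)(C)C)[C@@]2(C)CC[C@@H](OC(=O)CC(C)C)[C@](C)(CO[Si](c3ccccc3)(c3ccccc3)C(C)(C)C)[C@@H]2[C@@H](B)C1 | intermediate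
25 | tert-butyl (13E)-19-(tert-butyldiphenylsilyloxy)-6α-hydroxy-3α-(3-methylbutanoyloxy)labda-8,13-dien-15-oate | CC1=C(CC/C(C)=C/C(=O)OC(C)(C)C)[C@@]2(C)CC[C@@H](OC(=O)CC(C)C)[C@](C)(CO[Si](c3ccccc3)(c3ccccc3)C(C)(C)C)[C@@H]2[C@@H](O)C1 | intermediate
26 | tert-butyl (13E)-19-(tert-butyldiphenylsilyloxy)-3α-(3-methylbutanoyloxy)-6-oxolabda-8,13-dien-15-oate | CC1=C(CC/C(C)=C/C(=O)OC(C)(C)C)[C@@]2(C)CC[C@@H](OC(=O)CC(C)C)[C@](C)(CO[Si](c3ccccc3)(c3ccccc3)C(C)(C)C)[C@@H]2C(=O)C1 | intermediate
27 | tert-butyl (13E)-19-(tert-butyldiphenylsilyloxy)-6β-hydroxy-3α-(3-methylbutanoyloxy)labda-8,13-dien-15-oate | CC1=C(CC/C(C)=C/C(=O)OC(C)(C)C)[C@@]2(C)CC[C@@H](OC(=O)CC(C)C)[C@](C)(CO[Si](c3ccccc3)(c3ccccc3)C(C)(C)C)[C@@H]2[C@H](O)C1 | intermediate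
28 | tert-butyl (13E)-19-(tert-butyldiphenylsilyloxy)-3α,6β-bis(3-methylbutanoyloxy)labda-8,13-dien-15-oate | CC1=C(CC/C(C)=C/C(=O)OC(C)(C)C)[C@@]2(C)CC[C@@H](OC(=O)CC(C)C)[C@](C)(CO[Si](c3ccccc3)(c3ccccc3)C(C)(C)C)[C@@H]2[C@H](OC(=O)CC(C)C)C1 | intermediate
29 | trimethylsilyl ester corresponding to 28 (not isolated) | CC1=C(CC/C(C)=C/C(=O)O[Si](C)(C)C)[C@@]2(C)CC[C@@H](OC(=O)CC(C)C)[C@](C)(CO[Si](c3ccccc3)(c3ccccc3)C(C)(C)C)[C@@H]2[C@H](OC(=O)CC(C)C)C1 | intermediate
30 | (13E)-19-(tert-butyldiphenylsilyloxy)-3α,6β-bis(3-methylbutanoyloxy)labda-8,13-dien-15-oic acid | CC1=C(CC/C(C)=C/C(=O)O)[C@@]2(C)CC[C@@H](OC(=O)CC(C)C)[C@](C)(CO[Si](c3ccccc3)(c3ccccc3)C(C)(C)C)[C@@H]2[C@H](OC(=O)CC(C)C)C1 | intermediate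
31 | (13E)-19-hydroxy-3α,6β-bis(3-methylbutanoyloxy)labda-8,13-dien-15-oic acid (CNP0272110.1) | CC1=C(CC/C(C)=C/C(=O)O)[C@@]2(C)CC[C@@H](OC(=O)CC(C)C)[C@](C)(CO)[C@@H]2[C@H](OC(=O)CC(C)C)C1 | target

**Step count**

Total steps: 21. Longest linear sequence: 21 steps (1 to 31); 10, 13 and 18 are bought and used directly.

**Steps most likely to fail**

Step 9 (intramolecular Diels–Alder reaction). The bridged transition state may not be reached before other thermal processes take over: [1,5]-hydrogen shift from the Z-methyl of the diene, ene reactions of the ynoate, or oligomerisation. Fallback with known chemistry, setting out from 11 and returning at 16: the triethylsilyl ether 11 (no free hydroxyl) is combined with but-2-ynal and catalytic Me2AlCl in CH2Cl2 at low temperature, an intermolecular Lewis acid-promoted Diels–Alder reaction of an alkynal with a 2,6,6-trisubstituted 1-vinylcyclohexene. The unhindered, most nucleophilic C7 terminus bonds to the β-carbon of the ynal, so the formyl-bearing carbon ends on C10 and gives the 5,8-dien-11-al F1. Without the tether, the C10 configuration rests only on approach anti to the pseudoaxial C19 group, and a face isomer would have to be removed by chromatography. NaBH4/CeCl3 then reduces the enal to the allylic alcohol F2, and PPTS in methanol removes the triethylsilyl group to give diol 16, bypassing lactone 15.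

Step 2 (desymmetrising hydrogenation). The two enantiotopic carbonyls may be discriminated incompletely, a non-chelated or diketone-chelated pathway may erode the anti relationship, the second carbonyl may be reduced, or formaldehyde may be lost by retro-aldol cleavage. Fallback, setting out from 2 and returning at 3: Me4NBH(OAc)3 in MeCN/AcOH at −20 °C reduces 2 by intramolecular hydride delivery from the primary hydroxyl to the racemic anti diol, that is 3 together with its enantiomer F3. The racemate is acetalised with (−)-menthone under acid catalysis to the diastereomeric spiro-acetals F4 (from 3) and F5 (from F3), which are separated by chromatography or crystallisation. Mild acid methanolysis of F4 returns 3 as a single enantiomer.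

Step 16 (hydroboration in the presence of the enoate). Chemoselectivity may be lost: borane may add to or reduce the conjugated ester at a rate comparable to its slow addition to the doubly neopentylic C5=C6.

**Further compounds**

F1 | step 9 | 19-(tert-butyldiphenylsilyloxy)-3α-(triethylsilyloxy)-12,13,14,15,16-pentanorlabda-5,8-dien-11-al | CC1=C(C=O)[C@@]2(C)CC[C@@H](O[Si](CC)(CC)CC)[C@](C)(CO[Si](c3ccccc3)(c3ccccc3)C(C)(C)C)C2=CC1
F2 | step 9 | 19-(tert-butyldiphenylsilyloxy)-3α-(triethylsilyloxy)-12,13,14,15,16-pentanorlabda-5,8-dien-11-ol | CC1=C(CO)[C@@]2(C)CC[C@@H](O[Si](CC)(CC)CC)[C@](C)(CO[Si](c3ccccc3)(c3ccccc3)C(C)(C)C)C2=CC1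
F3 | step 2 | (2R,3S)-3-hydroxy-2-(hydroxymethyl)-2-methylcyclohexan-1-one (enantiomer of 3) | O=C1CCC[C@H](O)[C@@]1(C)CO
F4 | step 2 | spiro-acetal of 3 with (−)-menthone (spiro center not specified) | CC(C)[C@@H]1CC[C@@H](C)CC12OC[C@]3(C)C(=O)CCC[C@H]3O2
F5 | step 2 | spiro-acetal of F3 with (−)-menthone (spiro center not specified) | CC(C)[C@@H]1CC[C@@H](C)CC12OC[C@@]3(C)C(=O)CCC[C@@H]3O2
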